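## Structural features

The target is 2,3,4,6-tetrabromo-1H-indole: a benzene ring and a pyrrole ring fused through the C3a–C7a bond, with bromine on C2 and C3 of the pyrrole ring and on C4 and C6 of the benzene ring, hydrogen on C5 and C7, and a free N1–H. It has no stereocenter, so the whole problem is one of regiochemistry. C2 and C3 are the positions at which an indole reacts with electrophiles by nature. The 4,6-pattern with hydrogen on C5 cannot be reached by brominating an indole, so it has to be built into the benzene ring during ring construction; that is the real difficulty. The fragile elements are the four C–Br bonds, which rule out organolithium reagents, zerovalent palladium and dissolving metals once the ring system is complete, and the electron-rich 2,3-dibromopyrrole unit with free N–H, which is sensitive to acid, light and oxidation and is best made last. The key step uses the two adjacent ring-fusion carbons: C7a carries N1, C3a carries C3, and C4 next to C3a carries bromine. This is the substitution pattern left by a 3-bromoaryne, in which a nucleophile bonds to the aryne carbon remote from bromine and the carbanion beside bromine takes an electrophile; a second bromine meta to the attacked carbon ends up on C6.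

## Logic of the disconnections

16 ⇒ 14 (through 15). The C3–Br and C2–Br bonds are cut first. Both carbons are the innately nucleophilic positions of the indole, so one electrophilic bromine source can serve both in one flask, C3 first and C2 second. The gain is that the most sensitive array is absent from every earlier intermediate. The forward step must brominate a deactivated indole twice without attack on C5 or C7 and without oxidation at C2.

14 ⇒ 13. The N1–S bond is cut. The sulfonyl group is needed earlier, as the acidifying group that lets nitrogen add to an aryne and as protection during dehydration, but it must be gone before bromination because C2 substitution depends on the free N–H indole. The forward step must cleave a sulfonamide without touching two aryl bromides.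

13 ⇒ 12 ⇒ 11. The C2=C3 double bond is traced back to a C3 carbinol and then to a C3 ketone, so two C–H bonds and one C–O bond are adjusted and no skeletal bond is cut. The ketone is exactly what an acylation at C3a leaves behind, which turns the indole into an annulation product. The forward steps are a hydride reduction and a dehydration that tolerate aryl bromides; the one transient stereocenter in 12 needs no control.

11 ⇒ 5 + 8 (through 10 and 9). The N1–C7a and C3–C3a bonds are cut, which removes the five-membered ring and leaves a two-atom aryne component and an N–C–C component. The silicon-bearing carbon of 5 maps onto C7a, the triflate-bearing carbon onto C3a, the bromine beside the triflate onto C4–Br and the para bromine onto C6–Br. The gain is large: both ring-forming bonds and the whole 4,6-dibromo pattern come from one operation on two simple partners. The forward step needs nitrogen to add to the aryne carbon remote from bromine, and needs the resulting carbanion to acylate faster than it loses bromide or picks up a proton.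

5 ⇒ 4 ⇒ 3 ⇒ 2 ⇒ 1. The O–S bond, then the C–Si bond (returned to oxygen) and finally the O–Si bond are cut, back to a symmetrical phenol whose two ortho bromines are equivalent. One of them is traded for silicon, the other stays as the future C4–Br, and the para bromine becomes C6–Br. The forward step needs halogen–metal exchange at an ortho bromine in preference to the para bromine and in preference to attack at silicon.

8 ⇒ 6 + 7. The N–S bond is cut, back to an amino ester salt and a sulfonyl chloride. The only requirement is mono-sulfonylation.

## Other disconnections considered

Alternative 1: The cut removes three bonds of the benzene ring at once (C3a–C7a, C4–C5, C6–C7). In the forward direction the tethered ynamide–silylalkyne A2 and ethynyltrimethylsilane A3 would be joined by RhCl(PPh3)3 in a [2+2+2] cyclotrimerisation, closing both the pyrroline and the benzene ring of the disilylindoline A1. Double ipso-bromodesilylation would then give A4, dehydrogenation of the indoline would give 13, and the route would finish as steps 7 and 8.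
- In favour: the 4,6-pattern is written into the alkyne partners, the conditions are neutral, and no carbanion ever sits beside a leaving group. On this last point the alternative is the better of the two, since the bromide-loss hazard of the aryne plan is absent.
- Against: A2 is a terminal N-ethynyl sulfonamide that needs roughly three to four steps and is prone to hydration. The orientation of A3 (its silicon meta rather than ortho to the C4 silicon) rests on steric bias alone, and self-trimerisation of A3 competes. Bromine arrives masked as silicon, which costs two extra operations. In A1 both silicon-bearing carbons are meta to nitrogen, while C5 and C7 are para and ortho to it, so direct C–H bromination could compete with ipso attack.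
- Comparison: on structure the two plans are equal, since both fix C4 and C6 by construction. On mechanism the alternative avoids anionic intermediates but takes on a less predictable halodesilylation. On step economy it should need eight or nine steps, equal to or slightly longer than the chosen plan.

Alternative 2: The cut is N1–C7a. Forward, a Knoevenagel condensation of 2,4-dibromobenzaldehyde A7 with methyl azidoacetate A8 would give the azidocinnamate A6. Heating A6 in xylene (Hemetsberger–Knittel reaction) expels N2, and the vinyl nitrene inserts into the only free ortho C–H to give the indole-2-carboxylate A5. Saponification to the acid A9, protodecarboxylation to 14 and step 8 would complete the synthesis.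
- In favour: one ortho position of the aryl ring is blocked by bromine, so the regiochemistry is fixed by the substrate and does not depend on the polarisation of an aryne; here the alternative is equal or better. No ionic intermediate can lose bromide. The sequence is about five steps, clearly better in step economy than the eight of the chosen plan.
- Against: A8 and A6 are energetic azides and A6 must be heated, which is the main safety objection. The condensation of the ortho-substituted aldehyde A7 with the base-sensitive A8 is the usual weak point of this indole synthesis. The C2 ester is surplus, and removing it from A9 calls for a hot Cu/quinoline decarboxylation under which aryl bromides may be reduced or coupled. A brominative decarboxylation of A9 that placed the C2 bromine directly would be attractive but would have to be developed.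
- Comparison: shorter and structurally more certain, but less safe and with a harsh defunctionalisation near the end. The chosen plan runs at or near room temperature throughout and carries no superfluous carbon.

Alternative 3: The cut is N1–C2, with C2 keeping its bromine. Forward, 2-amino-4,6-dibromobenzaldehyde A12 would be converted by Ramirez olefination (CBr4/PPh3) and N-mesylation into the gem-dibromoolefin A11. Cs2CO3 in DMF would deprotonate the sulfonamide and close the ring onto the dibromovinyl group to give the 2-bromoindole A10, by direct vinylic substitution or by elimination to a bromoalkyne followed by 5-endo-dig amination. C3 bromination and removal of the methanesulfonyl group would give 16.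
- In favour: the C2 bromine arrives with the ring closure, so the less certain second bromination of the chosen plan (C2 of 15) is avoided; on this point the alternative is the better. The closure is mild and metal-free.
- Against: A12 is not a common catalogue compound. Making it moves the regiochemical problem onto classical arene chemistry (a 1,2,3,5-tetrasubstituted benzene with amino, formyl and two bromo groups) and should cost about four steps. Ortho-aminobenzaldehydes self-condense, and the formyl group of A12 is flanked on both sides.
- Comparison: on structure it handles C2 better and C4/C6 worse. On mechanism it is comparably reliable and free of ortho-bromoaryl anions. On step economy it should need eight or nine steps, equal to or slightly longer than the chosen plan.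

Key step: step 4

Remark: 12 is formed and used as the racemate, because its only stereocenter (C3) is removed in step 6. Tosyl means 4-methylbenzenesulfonyl throughout.

## Steps

Step 1
Reactants: 1 2,4,6-tribromophenol
Product: 2 trimethyl(2,4,6-tribromophenoxy)silane
Conditions: HMDS (0.7 equiv), THF, 70 °C; volatiles removed in vacuo, crude used dry
Reagents that add atoms: hexamethyldisilazane, C[Si](C)(C)N[Si](C)(C)C
Why: O-silylation of an acidic phenol by a silazane with loss of ammonia; the reaction is clean enough that the moisture-sensitive ether can be carried on without purification.

Step 2
Reactants: 2 trimethyl(2,4,6-tribromophenoxy)silane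
Product: 5 2,4-dibromo-6-(trimethylsilyl)phenyl trifluoromethanesulfonate, via 3,5-dibromo-2-(trimethylsilyloxy)phenyllithium 3 (not isolated), via lithium 2,4-dibromo-6-(trimethylsilyl)phenoxide 4 (not isolated)
Conditions: n-BuLi (1.05 equiv), THF, −100 → −78 °C; then Tf2O (1.2 equiv), −100 °C → rt
Reagents that add atoms: trifluoromethanesulfonic anhydride, O=S(=O)(OS(=O)(=O)C(F)(F)F)C(F)(F)F
Why: Bromine–lithium exchange should occur at one of the two equivalent ortho bromines, where the aryllithium is stabilised by the adjacent oxygen, and 3 has no bromine ortho to lithium, so it cannot collapse to an aryne. The anionic 1,3 O→C silyl shift (retro-Brook rearrangement) then gives phenoxide 4, which is O-sulfonylated by Tf2O.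

Step 3
Reactants: 6 glycine methyl ester hydrochloride; 7 p-toluenesulfonyl chloride
Product: 8 methyl N-tosylglycinate
Conditions: Et3N (2.2 equiv), CH2Cl2, 0 °C → rt
Reagents that add atoms: none
Why: N-sulfonylation of the primary amine freed from its hydrochloride; the reaction stops at the mono-sulfonamide because the product N–H is far less nucleophilic than the amine.

Step 4
Reactants: 5 2,4-dibromo-6-(trimethylsilyl)phenyl trifluoromethanesulfonate; 8 methyl N-tosylglycinate
Product: 11 4,6-dibromo-1-tosylindolin-3-one, via 3,5-dibromobenzyne 9 (not isolated), via caesium aryl anion adduct 10 (not isolated)
Conditions: CsF (3 equiv), MeCN, rt → 40 °C; 8 (1.5 equiv), 5 added slowly by syringe pump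
Reagents that add atoms: none
Why: Fluoride attacks the silicon of 5 and triflate leaves from the neighbouring carbon, so that aryne 9 is formed between the former C–Si and C–O carbons (fluoride-induced 1,2-elimination of an ortho-silylaryl triflate). The sulfonamide of 8, deprotonated under the fluoride conditions, adds through nitrogen to the aryne carbon that carried silicon, the one remote from the flanking bromine; this forms N1–C7a and leaves the negative charge of 10 on the carbon beside bromine, the future C3a. Anion 10 then attacks the ester carbonyl, separated from the carbanion by three atoms, in a 5-exo-trig closure, and the tetrahedral intermediate expels methoxide, which forms C3–C3a and the ketone of 11; this is the only ring closed in the step. The closest known reaction type is the fluoride-triggered aryne annulation of N–H/ester pairs (N-sulfonyl amino esters to indolin-3-ones, anthranilates to acridones), which follows the same order of N-arylation and acylation. No stereocenter is created. The selectivity needed is regiochemical: the bromine next to the triple bond withdraws electron density and distorts the aryne so that the distal carbon is the electrophilic one and the carbanion develops ortho to bromine, and the bulk of the sulfonamide pushes the same way; the second bromine is meta to the attacked carbon and para to the carbanion and should have only a small influence. The chemoselectivity needed is that acylation of 10 outruns loss of bromide and protonation; the favourable five-membered closure secures this, and slow addition of 5 to an excess of 8 keeps the aryne away from the C2-acidic product 11.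

Step 5
Reactants: 11 4,6-dibromo-1-tosylindolin-3-one
Product: 12 4,6-dibromo-1-tosylindolin-3-ol (racemic)
Conditions: NaBH4 (1.2 equiv), MeOH/THF 1:1, 0 °C
Reagents that add atoms: none
Why: Borohydride 1,2-reduction of an aryl ketone, to which aryl bromides and the sulfonamide are inert; the new C3 stereocenter is formed without control as the racemate, which is acceptable because step 6 removes it.

Step 6
Reactants: 12 4,6-dibromo-1-tosylindolin-3-ol
Product: 13 4,6-dibromo-1-tosyl-1H-indole
Conditions: TsOH·H2O (10 mol%), toluene, 80 °C
Reagents that add atoms: none
Why: Acid-catalysed E1 dehydration of a benzylic carbinol, in which loss of a C2 proton is driven by aromatisation to the indole; the N-sulfonyl group keeps the product from acid-induced oligomerisation.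

Step 7
Reactants: 13 4,6-dibromo-1-tosyl-1H-indole
Product: 14 4,6-dibromo-1H-indole
Conditions: KOH (5 equiv), EtOH/THF/H2O, 70 °C
Reagents that add atoms: none
Why: Nucleophilic cleavage of the N–S bond by hydroxide at sulfur, made easier because the dibromoindolide is a good leaving group; the aryl bromides carry no activating group for nucleophilic aromatic substitution, and the aqueous medium avoids N-alkylation by a sulfonate ester.

Step 8
Reactants: 14 4,6-dibromo-1H-indole
Product: 16 2,3,4,6-tetrabromo-1H-indole, via 3,4,6-tribromo-1H-indole 15 (not isolated)
Conditions: NBS (2.1 equiv), SiO2, CH2Cl2, 0 °C → rt, dark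
Reagents that add atoms: N-bromosuccinimide, O=C1CCC(=O)N1Br
Why: Electrophilic bromination of the indole: the first equivalent substitutes C3 to give 15 and the second is delivered to C2 (attack at C3 again, then 1,2-shift of bromine and loss of the proton). The benzene ring already carries two bromines and should be too deactivated to compete, and dry, dark conditions suppress oxidation at C2.

## Compound list

1 | 2,4,6-tribromophenol | Oc1c(Br)cc(Br)cc1Br | starting material
2 | trimethyl(2,4,6-tribromophenoxy)silane | C[Si](C)(C)Oc1c(Br)cc(Br)cc1Br | intermediate
3 | 3,5-dibromo-2-(trimethylsilyloxy)phenyllithium | [Li]c1cc(Br)cc(Br)c1O[Si](C)(C)C | intermediate (not isolated)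
4 | lithium 2,4-dibromo-6-(trimethylsilyl)phenoxide | [Li+].[O-]c1c(Br)cc(Br)cc1[Si](C)(C)C | intermediate (not isolated)
5 | 2,4-dibromo-6-(trimethylsilyl)phenyl trifluoromethanesulfonate | C[Si](C)(C)c1cc(Br)cc(Br)c1OS(=O)(=O)C(F)(F)F | intermediate
6 | glycine methyl ester hydrochloride | COC(=O)CN.Cl | starting material
7 | p-toluenesulfonyl chloride | Cc1ccc(cc1)S(=O)(=O)Cl | starting material
8 | methyl N-tosylglycinate | COC(=O)CNS(=O)(=O)c1ccc(C)cc1 | intermediate
9 | 3,5-dibromobenzyne | BrC1=CC(Br)=CC#C1 | intermediate (not isolated)
10 | caesium 2,4-dibromo-6-[N-(2-methoxy-2-oxoethyl)-N-tosylamino]benzenide | [Cs+].COC(=O)CN(C1=CC(Br)=CC(Br)=[C-]1)S(=O)(=O)c1ccc(C)cc1 | intermediate (not isolated)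
11 | 4,6-dibromo-1-tosylindolin-3-one | Cc1ccc(cc1)S(=O)(=O)N1CC(=O)c2c(Br)cc(Br)cc21 | intermediate
12 | 4,6-dibromo-1-tosylindolin-3-ol (racemic) | Cc1ccc(cc1)S(=O)(=O)N1CC(O)c2c(Br)cc(Br)cc21 | intermediate
13 | 4,6-dibromo-1-tosyl-1H-indole | Cc1ccc(cc1)S(=O)(=O)n1ccc2c(Br)cc(Br)cc21 | intermediate
14 | 4,6-dibromo-1H-indole | Brc1cc(Br)c2cc[nH]c2c1 | intermediate
15 | 3,4,6-tribromo-1H-indole | Brc1cc(Br)c2c(Br)c[nH]c2c1 | intermediate (not isolated)
16 | 2,3,4,6-tetrabromo-1H-indole | Brc1cc(Br)c2c(Br)c(Br)[nH]c2c1 | target

## Step count and least certain steps

Total: 8 steps. Longest linear sequence: 7 steps (steps 1, 2, 4, 5, 6, 7, 8 from 1); step 3 supplies the second partner of step 4.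

Step 4 (key step). Several processes could compete with the annulation:
- loss of bromide from carbanion 10 before it acylates, which would open a second aryne and lead to oligomeric amination;
- protonation of 10 by free sulfonamide or solvent before ring closure;
- erosion of the site of nitrogen addition by the second bromine;
- attack of the nucleophile at the triflate sulfur of the electron-poor precursor instead of fluoride at silicon;
- further arylation of the enolisable product.

A less acidic medium (THF with a crown ether) is a first adjustment. The fallback replaces the aryne by a classical indoxyl closure; it sets out from 7 and comes back at 11. Compound 7 is condensed with commercial 3,5-dibromoaniline (pyridine, CH2Cl2) to give N-(3,5-dibromophenyl)-4-methylbenzenesulfonamide F1. N-alkylation with methyl bromoacetate (K2CO3, DMF) gives methyl N-(3,5-dibromophenyl)-N-tosylglycinate F2. LiOH in THF/H2O gives N-(3,5-dibromophenyl)-N-tosylglycine F3. (COCl)2 with catalytic DMF gives N-(3,5-dibromophenyl)-N-tosylglycyl chloride F4, and AlCl3 in 1,2-dichloroethane should close it by intramolecular Friedel–Crafts acylation to 11. The two positions ortho to nitrogen are equivalent, and each lies ortho to one bromine and para to the other, so only the 4,6-dibromo isomer can form. The cost is a deactivated ring in the acylation and three more steps.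

Step 2. The silyl ether of so acidic a phenol is a good silyl donor, so attack of n-BuLi at silicon with release of the phenoxide could compete with exchange; exchange at the para bromine and double exchange are the other risks. The fallback avoids an O–Si bond during the exchange; it sets out from 1 and comes back at 5. Phenol 1 is treated with n-BuLi (2.1 equiv, Et2O/THF, −78 °C → 0 °C): the first equivalent makes the lithium phenoxide and the second exchanges an ortho bromine under direction by the O–Li group, giving lithium 2,4-dibromo-6-lithiophenoxide F5. Excess Me3SiCl silylates carbon and oxygen to give [3,5-dibromo-2-(trimethylsilyloxy)phenyl]trimethylsilane F6. K2CO3 in MeOH removes the O-silyl group to give 2,4-dibromo-6-(trimethylsilyl)phenol F7, which is isolated and purified, and Tf2O with pyridine in CH2Cl2 gives 5.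

Step 8. The second bromination could stall, because 15 is deactivated by three bromines and C3 is crowded by the peri bromine on C4. Traces of water could divert the intermediate to oxidation at C2, and acid formed in the reaction could degrade the product. The fallback brings in the C2 bromine from a lactam carbonyl instead of by electrophilic substitution; it sets out from 14 and comes back at 16. Indole 14 is oxidised with pyridinium tribromide (3 equiv) in tert-butanol to 3,3,4,6-tetrabromoindolin-2-one F8. Zn in AcOH at rt removes the two bromines alpha to the carbonyl and should leave the aryl bromides, giving 4,6-dibromoindolin-2-one F9. POBr3 with imidazole in 1,2-dichloroethane at 80 °C converts the lactam into 2,4,6-tribromo-1H-indole F10. One equivalent of NBS in THF at 0 °C then brominates the free C3 position to give 16.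

## Further compounds

F1 | step 4 | N-(3,5-dibromophenyl)-4-methylbenzenesulfonamide | Cc1ccc(cc1)S(=O)(=O)Nc1cc(Br)cc(Br)c1
F2 | step 4 | methyl N-(3,5-dibromophenyl)-N-tosylglycinate | COC(=O)CN(c1cc(Br)cc(Br)c1)S(=O)(=O)c1ccc(C)cc1
F3 | step 4 | N-(3,5-dibromophenyl)-N-tosylglycine | OC(=O)CN(c1cc(Br)cc(Br)c1)S(=O)(=O)c1ccc(C)cc1
F4 | step 4 | N-(3,5-dibromophenyl)-N-tosylglycyl chloride | ClC(=O)CN(c1cc(Br)cc(Br)c1)S(=O)(=O)c1ccc(C)cc1
F5 | step 2 | lithium 2,4-dibromo-6-lithiophenoxide | [Li]Oc1c(Br)cc(Br)cc1[Li]
F6 | step 2 | [3,5-dibromo-2-(trimethylsilyloxy)phenyl]trimethylsilane | C[Si](C)(C)Oc1c(Br)cc(Br)cc1[Si](C)(C)C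
F7 | step 2 | 2,4-dibromo-6-(trimethylsilyl)phenol | Oc1c(Br)cc(Br)cc1[Si](C)(C)C
F8 | step 8 | 3,3,4,6-tetrabromoindolin-2-one | O=C1Nc2cc(Br)cc(Br)c2C1(Br)Br
F9 | step 8 | 4,6-dibromoindolin-2-one | O=C1Cc2c(Br)cc(Br)cc2N1
F10 | step 8 | 2,4,6-tribromo-1H-indole | Brc1cc(Br)c2cc(Br)[nH]c2c1
A1 | alternative 1 | 1-tosyl-4,6-bis(trimethylsilyl)indoline | Cc1ccc(cc1)S(=O)(=O)N1CCc2c1cc(cc2[Si](C)(C)C)[Si](C)(C)C
A2 | alternative 1 | N-ethynyl-4-methyl-N-[4-(trimethylsilyl)but-3-yn-1-yl]benzenesulfonamide | C#CN(CCC#C[Si](C)(C)C)S(=O)(=O)c1ccc(C)cc1
A3 | alternative 1 | ethynyltrimethylsilane | C#C[Si](C)(C)C
A4 | alternative 1 | 4,6-dibromo-1-tosylindoline | Cc1ccc(cc1)S(=O)(=O)N1CCc2c(Br)cc(Br)cc21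
A5 | alternative 2 | methyl 4,6-dibromo-1H-indole-2-carboxylate | COC(=O)c1cc2c(Br)cc(Br)cc2[nH]1
A6 | alternative 2 | methyl (Z)-2-azido-3-(2,4-dibromophenyl)acrylate | COC(=O)/C(N=[N+]=[N-])=C/c1ccc(Br)cc1Br
A7 | alternative 2 | 2,4-dibromobenzaldehyde | O=Cc1ccc(Br)cc1Br
A8 | alternative 2 | methyl azidoacetate | COC(=O)CN=[N+]=[N-]
A9 | alternative 2 | 4,6-dibromo-1H-indole-2-carboxylic acid | OC(=O)c1cc2c(Br)cc(Br)cc2[nH]1
A10 | alternative 3 | 2,4,6-tribromo-1-(methylsulfonyl)-1H-indole | CS(=O)(=O)n1c(Br)cc2c(Br)cc(Br)cc21
A11 | alternative 3 | N-[3,5-dibromo-2-(2,2-dibromovinyl)phenyl]methanesulfonamide | CS(=O)(=O)Nc1cc(Br)cc(Br)c1C=C(Br)Br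
A12 | alternative 3 | 2-amino-4,6-dibromobenzaldehyde | Nc1cc(Br)cc(Br)c1C=O
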